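The two pyranone rings are disconnected at their O1–C2 bonds, which unravels the biflavonoid to an acyclic bis(2-hydroxyaryl) ynone–enone. Its two identical 5,7-dioxygenated A rings, each with the phenol oxygen and the acyl carbon on neighbouring carbons (C8a, C4a), come in one operation from insertion of two 3,5-bis(benzyloxy)benzynes into the C–O bonds of a propiolic/α-arylcinnamic diacid. The key step exploits the 1,5-relationship between each A-ring phenol oxygen and the β-carbon C2 of the C4-carbonyl-conjugated C2–C3 unsaturation of ring C. One chiral bifunctional squaramide closes both rings by oxa-Michael addition, the flavanone O1–C2 bond enantioselectively, and C3 settles as the 2,3-trans epimer.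

Key step: step 7

Assumption: the quinine-derived squaramide is taken as the catalyst that delivers the (2R) closure; the sense of induction on this substrate has to be confirmed, and the quinidine-derived pseudoenantiomer is the direct replacement if the opposite face is favoured.

Step 1
Reactants: 1 3,5-bis(benzyloxy)phenol
Product: 2 2-bromo-3,5-bis(benzyloxy)phenol
Conditions: NBS (1.0 equiv), CH2Cl2, −78 °C
Reagents that add atoms: N-bromosuccinimide, O=C1CCC(=O)N1Br
Why: Electrophilic aromatic bromination in a non-polar solvent at low temperature should go ortho to the free hydroxyl (hydrogen-bond-assisted delivery) at C2 and not at C4, which is flanked by two benzyloxy groups.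

Step 2
Reactants: 2 2-bromo-3,5-bis(benzyloxy)phenol
Product: 5 3,5-bis(benzyloxy)-2-(trimethylsilyl)phenyl trifluoromethanesulfonate, via aryl trimethylsilyl ether 3 (not isolated), via lithium 2-silylphenoxide 4 (not isolated)
Conditions: HMDS, THF, 70 °C, then evaporate; n-BuLi, THF, −78 °C; Tf2O, −78 °C
Reagents that add atoms: hexamethyldisilazane, C[Si](C)(C)N[Si](C)(C)C; trifluoromethanesulfonic anhydride, O=S(=O)(OS(=O)(=O)C(F)(F)F)C(F)(F)F
Why: O-silylation, bromine–lithium exchange and retro-Brook 1,3-O→C silyl shift should give the lithium 2-silylphenoxide, which triflic anhydride traps on oxygen (the standard route to 2-silylaryl triflates).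

Step 3
Reactants: 6 2-(5-bromo-2-hydroxyphenyl)acetic acid
Product: 8 2-[2-(benzyloxy)-5-bromophenyl]acetic acid, via benzyl ester 7 (not isolated)
Conditions: BnBr (2.2 equiv), K2CO3, DMF, 60 °C; then NaOH, H2O/MeOH, 50 °C; HCl work-up
Reagents that add atoms: benzyl bromide, BrCc1ccccc1
Why: Williamson benzylation of phenoxide and carboxylate followed by saponification of the benzyl ester should leave only the aryl benzyl ether.

Step 4
Reactants: 8 2-[2-(benzyloxy)-5-bromophenyl]acetic acid; 9 4-(benzyloxy)benzaldehyde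
Product: 10 (E)-2-[2-(benzyloxy)-5-bromophenyl]-3-[4-(benzyloxy)phenyl]prop-2-enoic acid
Conditions: Ac2O, Et3N, 110 °C; then H2O, 60 °C
Reagents that add atoms: none
Why: Perkin condensation (Oglialoro variant) of the mixed-anhydride enolate with the aldehyde and elimination should give the (E)-acid with the two aryl groups cis, the usual outcome for α-arylcinnamic acids.

Step 5
Reactants: 10 (E)-2-[2-(benzyloxy)-5-bromophenyl]-3-[4-(benzyloxy)phenyl]prop-2-enoic acid; 11 propiolic acid
Product: 12 (E)-2-[2-(benzyloxy)-5-(2-carboxyethynyl)phenyl]-3-[4-(benzyloxy)phenyl]prop-2-enoic acid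
Conditions: Pd(PPh3)2Cl2 (5 mol %), dppb (10 mol %), DBU (3 equiv), DMSO, 50 °C; HCl work-up
Reagents that add atoms: none
Why: Copper-free Sonogashira coupling of the aryl bromide with propiolate (as its DBU salt) below the decarboxylation temperature should keep the alkynyl carboxyl group.

Step 6
Reactants: 12 the diacid; 5 3,5-bis(benzyloxy)-2-(trimethylsilyl)phenyl trifluoromethanesulfonate (2.4 equiv)
Product: 16 acyclic bis(2-hydroxyaryl) ynone–enone, via dipotassium dicarboxylate 13 (not isolated), via 3,5-bis(benzyloxy)benzyne 14 (not isolated), via dipotassium bis-phenoxide 15 (not isolated)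
Conditions: KH (2.0 equiv), THF, 0 °C; then 5, KF, 18-crown-6, THF, 0 °C to rt; cold aqueous KH2PO4 quench
Reagents that add atoms: none
Why: Aryne insertion into the carboxylate C–O bond, twice: each carboxylate oxygen adds to the aryne carbon remote from the 3-benzyloxy group (C1, the former triflate carbon) because that group's inductive effect stabilises the developing anion at the adjacent C2, the C2 aryl anion attacks the ester carbonyl and the four-membered alkoxide opens to the 2-acylphenoxide (anionic ortho-Fries-type shift), and without a proton source both phenoxides should stay open because conjugate closure would give far more basic carbanions.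

Step 7
Reactants: 16 acyclic bis(2-hydroxyaryl) ynone–enone
Product: 18 hexa-O-benzyl ether of the target (2R,3S), via flavone–chalcone 17 (not isolated)
Conditions: quinine-derived 3,5-bis(trifluoromethyl)phenyl squaramide (9-amino-9-deoxy-epi-quinine squaramide, 10 mol %), PhMe, −20 °C to 0 °C
Reagents that add atoms: none
Why: Proposed new method: the quinuclidine nitrogen of the catalyst deprotonates each 2-hydroxyaryl ketone and the squaramide N–H pair binds the adjacent carbonyl oxygen, so the more electrophilic ynone arm should close first by 6-endo-dig oxa-Michael addition and protonation (flavone 17), and the α-aryl enone arm then closes by 6-endo-trig oxa-Michael addition of the phenol oxygen O1 to the β-carbon C2, followed by protonation of the enol at C3. The closest known reaction type is the cinchona thiourea- or squaramide-catalysed enantioselective intramolecular oxa-Michael addition of 2'-hydroxychalcones activated by an α-ester group; an α-aryl chalcone without that ester has not been shown, which is why the step carries the label. C2 is set by the catalyst, which holds the phenoxide–ammonium ion pair and the hydrogen-bonded carbonyl so that one face of the C2=C3 bond is exposed to O1. C3 is set by substrate control: the α-aryl ketone epimerises under the amine to the diequatorial 2,3-trans isomer, so the (2R) centre dictates (3S). The step needs 6-endo-dig rather than 5-exo-dig closure on the ynone, which metal-free Michael-type closure secures, and it needs a negligible racemic background, which the neutral non-polar medium at −20 °C secures. Closure is driven by relief of the strain between the 6'-benzyloxy group and the twisted α-aryl enone, so the product should not revert.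

Step 8
Reactants: 18 hexa-O-benzyl ether of the target
Product: 19 the target, (2R,3S)-5,7-dihydroxy-3-[2-hydroxy-5-(5,7-dihydroxy-4-oxo-4H-chromen-2-yl)phenyl]-2-(4-hydroxyphenyl)chroman-4-one
Conditions: H2 (1 atm), 10% Pd/C, EtOAc/MeOH, rt
Reagents that add atoms: none
Why: Hydrogenolysis of the six aryl benzyl ethers under neutral conditions should leave the base-labile C2 and C3 centres untouched, and it is stopped after six equivalents of hydrogen because the flavone C2=C3 bond, the aryl ketones and the cyclic benzylic C2–O1 bond react much more slowly.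

Compound list

1 | 3,5-bis(benzyloxy)phenol | Oc1cc(OCc2ccccc2)cc(OCc2ccccc2)c1 | starting material
2 | 2-bromo-3,5-bis(benzyloxy)phenol | Oc1cc(OCc2ccccc2)cc(OCc2ccccc2)c1Br | intermediate
3 | [2-bromo-3,5-bis(benzyloxy)phenoxy]trimethylsilane | C[Si](C)(C)Oc1cc(OCc2ccccc2)cc(OCc2ccccc2)c1Br | intermediate
4 | lithium 3,5-bis(benzyloxy)-2-(trimethylsilyl)phenoxide | [Li+].[O-]c1cc(OCc2ccccc2)cc(OCc2ccccc2)c1[Si](C)(C)C | intermediate
5 | 3,5-bis(benzyloxy)-2-(trimethylsilyl)phenyl trifluoromethanesulfonate | O=S(=O)(Oc1cc(OCc2ccccc2)cc(OCc2ccccc2)c1[Si](C)(C)C)C(F)(F)F | intermediate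
6 | 2-(5-bromo-2-hydroxyphenyl)acetic acid | OC(=O)Cc1cc(Br)ccc1O | starting material
7 | benzyl 2-[2-(benzyloxy)-5-bromophenyl]acetate | O=C(Cc1cc(Br)ccc1OCc1ccccc1)OCc1ccccc1 | intermediate
8 | 2-[2-(benzyloxy)-5-bromophenyl]acetic acid | OC(=O)Cc1cc(Br)ccc1OCc1ccccc1 | intermediate
9 | 4-(benzyloxy)benzaldehyde | O=Cc1ccc(OCc2ccccc2)cc1 | starting material
10 | (E)-2-[2-(benzyloxy)-5-bromophenyl]-3-[4-(benzyloxy)phenyl]prop-2-enoic acid (carboxyl trans to the 4-benzyloxyphenyl group) | OC(=O)/C(=C/c1ccc(OCc2ccccc2)cc1)c1cc(Br)ccc1OCc1ccccc1 | intermediate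
11 | propiolic acid | C#CC(=O)O | starting material
12 | (E)-2-[2-(benzyloxy)-5-(2-carboxyethynyl)phenyl]-3-[4-(benzyloxy)phenyl]prop-2-enoic acid | OC(=O)/C(=C/c1ccc(OCc2ccccc2)cc1)c1cc(C#CC(=O)O)ccc1OCc1ccccc1 | intermediate
13 | dipotassium salt of diacid 12 | [K+].[K+].[O-]C(=O)/C(=C/c1ccc(OCc2ccccc2)cc1)c1cc(C#CC(=O)[O-])ccc1OCc1ccccc1 | intermediate
14 | 3,5-bis(benzyloxy)benzyne | C1#CC(OCc2ccccc2)=CC(OCc2ccccc2)=C1 | intermediate
15 | dipotassium bis-phenoxide of 16 | [K+].[K+].O=C(/C(=C/c1ccc(OCc2ccccc2)cc1)c1cc(C#CC(=O)c2c([O-])cc(OCc3ccccc3)cc2OCc2ccccc2)ccc1OCc1ccccc1)c1c([O-])cc(OCc2ccccc2)cc1OCc1ccccc1 | intermediate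
16 | (E)-1-[2,4-bis(benzyloxy)-6-hydroxyphenyl]-2-{2-(benzyloxy)-5-[3-(2,4-bis(benzyloxy)-6-hydroxyphenyl)-3-oxoprop-1-yn-1-yl]phenyl}-3-[4-(benzyloxy)phenyl]prop-2-en-1-one | O=C(/C(=C/c1ccc(OCc2ccccc2)cc1)c1cc(C#CC(=O)c2c(O)cc(OCc3ccccc3)cc2OCc2ccccc2)ccc1OCc1ccccc1)c1c(O)cc(OCc2ccccc2)cc1OCc1ccccc1 | intermediate
17 | (E)-1-[2,4-bis(benzyloxy)-6-hydroxyphenyl]-2-{2-(benzyloxy)-5-[5,7-bis(benzyloxy)-4-oxo-4H-chromen-2-yl]phenyl}-3-[4-(benzyloxy)phenyl]prop-2-en-1-one | O=C(/C(=C/c1ccc(OCc2ccccc2)cc1)c1cc(-c2cc(=O)c3c(OCc4ccccc4)cc(OCc4ccccc4)cc3o2)ccc1OCc1ccccc1)c1c(O)cc(OCc2ccccc2)cc1OCc1ccccc1 | intermediate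
18 | (2R,3S)-5,7-bis(benzyloxy)-3-{2-(benzyloxy)-5-[5,7-bis(benzyloxy)-4-oxo-4H-chromen-2-yl]phenyl}-2-[4-(benzyloxy)phenyl]chroman-4-one (2,3-trans) | O=C1c2c(OCc3ccccc3)cc(OCc3ccccc3)cc2O[C@@H](c2ccc(OCc3ccccc3)cc2)[C@@H]1c1cc(-c2cc(=O)c3c(OCc4ccccc4)cc(OCc4ccccc4)cc3o2)ccc1OCc1ccccc1 | intermediate
19 | (2R,3S)-5,7-dihydroxy-3-[2-hydroxy-5-(5,7-dihydroxy-4-oxo-4H-chromen-2-yl)phenyl]-2-(4-hydroxyphenyl)chroman-4-one (2,3-trans; CNP0324936.1) | O=C1c2c(O)cc(O)cc2O[C@@H](c2ccc(O)cc2)[C@@H]1c1cc(-c2cc(=O)c3c(O)cc(O)cc3o2)ccc1O | target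

Total step count: 8. Longest linear sequence: 6 steps (steps 3 to 8, from 6); the aryne precursor 5 is made in 2 steps and joins at step 6.

Steps most likely to fail

Step 7. The likely failure is weak enantiofacial discrimination at C2 of the unactivated α-aryl enone, or an uncatalysed closure that erodes the excess. The fallback uses known chemistry, sets out from 16 and comes back at 18. Both rings are closed with an achiral base (NaOAc, EtOH, 70 °C), which should give the racemic 2,3-trans product, that is 18 together with its (2S,3R) enantiomer, the ent-hexabenzyl ether F1. The two are separated by preparative chromatography on an amylose tris(3,5-dimethylphenylcarbamate) stationary phase. F1 is returned to the racemate by DBU-mediated ring opening and reclosure (retro-oxa-Michael/oxa-Michael) and separated again.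

Step 6. The likely failures are protonation of the ortho-aryl anion before the acyl shift (leaving plain aryl esters), arylation of the product phenoxides by excess aryne, and addition of fluoride or carboxylate to the ynone. The fallback sets out from 12 and 2 and comes back at 16. Double esterification of 12 with 2 (DCC, DMAP, CH2Cl2) should give the bis(2-bromoaryl) diester F2. Bromine–lithium exchange (n-BuLi, THF, −100 °C) generates the same ortho-metalated aryl esters that the aryne route passes through, and their anionic ortho-Fries shift should give the dilithium bis-phenoxide F3. Acetic acid at −78 °C converts F3 into 16.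

Step 5. The likely failures are decarboxylation of the arylpropiolic acid on palladium (giving terminal or diaryl alkynes) and slow oxidative addition of the electron-rich aryl bromide. The fallback sets out from 10 and comes back at 12. Sonogashira coupling of 10 with ethynyltrimethylsilane (Pd(PPh3)2Cl2, copper iodide CuI, Et3N, DMF, 70 °C) should give the silylalkyne acid F4. K2CO3 in MeOH should then give the terminal alkyne acid F5. Deprotonation of F5 with LiHMDS (2.2 equiv, THF, −78 °C), trapping with CO2 and acidification return 12.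

Further compounds

F1 | step 7 | (2S,3R)-5,7-bis(benzyloxy)-3-{2-(benzyloxy)-5-[5,7-bis(benzyloxy)-4-oxo-4H-chromen-2-yl]phenyl}-2-[4-(benzyloxy)phenyl]chroman-4-one | O=C1c2c(OCc3ccccc3)cc(OCc3ccccc3)cc2O[C@H](c2ccc(OCc3ccccc3)cc2)[C@H]1c1cc(-c2cc(=O)c3c(OCc4ccccc4)cc(OCc4ccccc4)cc3o2)ccc1OCc1ccccc1
F2 | step 6 | bis[2-bromo-3,5-bis(benzyloxy)phenyl] diester of diacid 12 | O=C(Oc1cc(OCc2ccccc2)cc(OCc2ccccc2)c1Br)/C(=C/c1ccc(OCc2ccccc2)cc1)c1cc(C#CC(=O)Oc2cc(OCc3ccccc3)cc(OCc3ccccc3)c2Br)ccc1OCc1ccccc1
F3 | step 6 | dilithium bis-phenoxide of 16 | [Li+].[Li+].O=C(/C(=C/c1ccc(OCc2ccccc2)cc1)c1cc(C#CC(=O)c2c([O-])cc(OCc3ccccc3)cc2OCc2ccccc2)ccc1OCc1ccccc1)c1c([O-])cc(OCc2ccccc2)cc1OCc1ccccc1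
F4 | step 5 | (E)-2-{2-(benzyloxy)-5-[(trimethylsilyl)ethynyl]phenyl}-3-[4-(benzyloxy)phenyl]prop-2-enoic acid | OC(=O)/C(=C/c1ccc(OCc2ccccc2)cc1)c1cc(C#C[Si](C)(C)C)ccc1OCc1ccccc1
F5 | step 5 | (E)-2-[2-(benzyloxy)-5-ethynylphenyl]-3-[4-(benzyloxy)phenyl]prop-2-enoic acid | OC(=O)/C(=C/c1ccc(OCc2ccccc2)cc1)c1cc(C#C)ccc1OCc1ccccc1
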